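**Retrosynthetic overview**

1. Feature: in this 3,3''-biflavanone the chain C4–C3–C3''–C4'' is a 2,3-disubstituted succinyl unit. Each carbonyl carbon (C4, C4'') is bonded to the ring A carbon (C4a, C4a'') ortho to the ether oxygen (O1, O1''), and C2 and C2'' are benzylic aryl ether carbons.
2. Key disconnection: C4–C4a and C4''–C4a'' by a double intramolecular Friedel–Crafts acylation of succinic acid 18. Ring C'' and then ring C are closed last, in one flask.
3. 18 comes from the C2-symmetric diol 8. The two different aryl ethers are formed with inversion at the benzylic carbons (cyclic sulfate opening, then Mitsunobu reaction) while CH2OSi groups stand in for the carboxyl groups.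
4. 8 comes from dilactone 6, made by a double Evans syn-aldol/lactonisation of the succinyl bis(oxazolidinone) 3 with 4-bromobenzaldehyde; this sets all four stereocentres.
5. After the key step: BBr3 while the B rings are still 4-bromophenyl, then ArBr → ArBpin → ArOH.

Key step: step 10

Remark on the chemistry: in both chromanone rings the 2,3-trans (diequatorial) arrangement is taken to be the more stable one, so any enolisation at C3 or C3'' from step 9 onwards should return the configuration drawn.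

**Route**

Step 1
Reactants: 1 succinyl chloride; 2 (R)-4-benzyl-1,3-oxazolidin-2-one
Product: 3 1,4-bis[(4R)-4-benzyl-2-oxo-1,3-oxazolidin-3-yl]butane-1,4-dione
Conditions: 2 (2.05 equiv), n-BuLi (2.05 equiv), THF, −78 °C; then 1 (1.0 equiv), −78 → 0 °C
Reagents that add atoms: none
Why: N-acylation of the lithiated oxazolidinone by both acid chloride groups (standard imide formation) should give the bis-imide; no stereocentre is formed.

Step 2
Reactants: 3 bis-imide; 4 4-bromobenzaldehyde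
Product: 6 (3R,3aR,6R,6aR)-3,6-bis(4-bromophenyl)tetrahydro-1H,3H-furo[3,4-c]furan-1,4-dione (cis-fused; both aryl groups exo), via double syn-aldol adduct 5 (not isolated)
Conditions: Bu2BOTf (2.4 equiv), i-Pr2NEt (2.8 equiv), CH2Cl2, −78 → 0 °C; 4 (2.6 equiv), −78 → 0 °C; H2O2, MeOH, pH 7 buffer, 0 °C; then Et3N, CH2Cl2, 23 °C
Reagents that add atoms: none
Why: Evans syn-aldol reaction run at both ends of the bis(Z-boron enolate): each Zimmerman–Traxler transition state is steered by its own (R)-benzyl auxiliary, so both carbinol carbons and both α-carbons should come out R (syn in each half, C2-symmetric overall), and each hydroxyl then acylates itself with the distal imide (5-exo-trig lactonisation), releasing the auxiliary and fixing the core as the cis-fused exo,exo-dilactone.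

Step 3
Reactants: 6 dilactone
Product: 7 (1R,2S,3S,4R)-1,4-bis(4-bromophenyl)-2,3-bis(hydroxymethyl)butane-1,4-diol
Conditions: LiBH4 (4 equiv), THF, 0 → 40 °C; aq. NH4Cl
Reagents that add atoms: none
Why: hydride reduction of both lactones to diols should leave the four stereocentres and the aryl bromides untouched.

Step 4
Reactants: 7 tetraol
Product: 8 (1R,2S,3S,4R)-1,4-bis(4-bromophenyl)-2,3-bis{[tert-butyl(diphenyl)silyl]oxymethyl}butane-1,4-diol
Conditions: TBDPSCl (2.1 equiv), imidazole (4 equiv), DMF, 0 °C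
Reagents that add atoms: tert-butyl(chloro)diphenylsilane, CC(C)(C)[Si](Cl)(c1ccccc1)c1ccccc1
Why: the bulky silyl chloride should silylate the two primary hydroxyls selectively over the hindered secondary benzylic ones (selective silyl ether formation).

Step 5
Reactants: 8 bis-silyl ether diol
Product: 10 (4R,5S,6S,7R)-4,7-bis(4-bromophenyl)-5,6-bis{[tert-butyl(diphenyl)silyl]oxymethyl}-1,3,2-dioxathiepane 2,2-dioxide, via cyclic sulfite 9 (not isolated)
Conditions: SOCl2 (1.3 equiv), Et3N (3 equiv), CH2Cl2, −20 → 0 °C; then RuCl3 (1 mol%), NaIO4 (1.5 equiv), MeCN/CH2Cl2/H2O, 0 °C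
Reagents that add atoms: thionyl chloride, O=S(Cl)Cl; sodium periodate, [Na+].[O-]I(=O)(=O)=O
Why: Sharpless cyclic sulfate synthesis (cyclic sulfite, then RuO4-catalysed oxidation at sulfur) should convert the C2-symmetric 1,4-diol into one seven-membered sulfate that activates both benzylic C–O bonds but lets only one be displaced.

Step 6
Reactants: 10 cyclic sulfate; 11 3-methoxyphenol
Product: 13 (1R,2S,3S,4S)-1,4-bis(4-bromophenyl)-2,3-bis{[tert-butyl(diphenyl)silyl]oxymethyl}-4-(3-methoxyphenoxy)butan-1-ol, via sulfate monoester cesium salt 12 (not isolated)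
Conditions: 11 (1.2 equiv), Cs2CO3 (1.3 equiv), DMF, 23 → 40 °C; then H2SO4 (cat.), H2O (2 equiv), THF, 23 °C
Reagents that add atoms: none
Why: nucleophilic opening of a cyclic sulfate: the phenoxide should attack one of the two homotopic benzylic carbons in an S_N2 step with inversion (R to S), the sulfate monoester anion left behind resists a second displacement, and its acid hydrolysis by S–O cleavage returns the other carbinol with its R configuration.

Step 7
Reactants: 13 mono-ether alcohol; 14 3,5-dimethoxyphenol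
Product: 15 (1S,2S,3S,4S)-1,4-bis(4-bromophenyl)-1-(3,5-dimethoxyphenoxy)-4-(3-methoxyphenoxy)-2,3-bis{[tert-butyl(diphenyl)silyl]oxymethyl}butane
Conditions: 14 (1.5 equiv), PPh3 (1.6 equiv), DIAD (1.6 equiv), toluene, 0 → 23 °C
Reagents that add atoms: none
Why: Mitsunobu etherification: the phenoxide should displace the alkoxyphosphonium ion in an S_N2 step with inversion (R to S), and the electron-poor 4-bromophenyl group disfavours the ionisation that would scramble this centre.

Step 8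
Reactants: 15 bis-ether
Product: 16 (2S,3S)-2-[(S)-(4-bromophenyl)(3-methoxyphenoxy)methyl]-3-[(S)-(4-bromophenyl)(3,5-dimethoxyphenoxy)methyl]butane-1,4-diol
Conditions: TBAF (3 equiv), AcOH (3 equiv), THF, 23 °C
Reagents that add atoms: none
Why: fluoride-mediated cleavage of the two silyl ethers, buffered with acetic acid, should free both primary alcohols without touching the benzylic aryl ethers.

Step 9
Reactants: 16 diol
Product: 18 (2R,3R)-2-[(S)-(4-bromophenyl)(3-methoxyphenoxy)methyl]-3-[(S)-(4-bromophenyl)(3,5-dimethoxyphenoxy)methyl]butanedioic acid, via dialdehyde 17 (not isolated)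
Conditions: Dess–Martin periodinane (3 equiv), NaHCO3, CH2Cl2, 0 → 23 °C; then NaClO2, NaH2PO4, 2-methylbut-2-ene, t-BuOH/THF/H2O, 0 °C
Reagents that add atoms: sodium chlorite, [Na+].[O-]Cl=O
Why: Dess–Martin oxidation with excess reagent (both hydroxyls are bound to iodine before either aldehyde forms, which avoids the lactol) followed at once by Pinnick oxidation keeps the β-aryloxy aldehydes away from base, so no phenoxide should be eliminated and the stereocentres should be retained.

Step 10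
Reactants: 18 succinic acid
Product: 22 (2S,3R)-2-(4-bromophenyl)-3-[(2S,3R)-2-(4-bromophenyl)-7-methoxy-4-oxochroman-3-yl]-5,7-dimethoxychroman-4-one, via cyclic anhydride 19 (not isolated), via keto acid 20 (not isolated), via mixed trifluoroacetic anhydride 21 (not isolated)
Conditions: (CF3CO)2O (8 equiv), CH2Cl2, 0 °C; then CF3SO3H (0.3 equiv), 0 → 23 °C
Reagents that add atoms: none
Why: Trifluoroacetic anhydride dehydrates the trans-diacid to the cyclic anhydride 19 (a succinic acid cannot be held as a bis(acid chloride), so the anhydride is used as the first acyl donor) and converts the carboxyl group freed by the first closure into its mixed anhydride 21, so that protonation by CF3SO3H provides an acylium-type electrophile first at C4'' and then at C4. Each acyl carbon is attacked by the carbon of the tethered aryloxy ring ortho to the ether oxygen and the arenium ion loses a proton, which is the intramolecular Friedel–Crafts acylation known to turn 3-aryloxy- and 3-aryl-3-aryloxypropanoic acids into chroman-4-ones and flavanones. Ring C'' and ring C both close in the 6-exo mode at the acyl carbon (carbonyl oxygen outside the ring), the seven-membered closure onto the far carbonyl being disfavoured. No stereocentre is created: C2 and C2'' are fixed in steps 6 and 7, and C3 and C3'', set in step 2 and now α to the ketones, can only settle in the diequatorial 2,3-trans arrangement they already have. The selectivity needed is closure para to the methoxy group of the 3-methoxyphenoxy ring (7-methoxy, not 5-methoxy chromanone), which the crowded position between the two oxygens secures, and survival of the benzylic C–O bonds, which the 4-bromophenyl groups and the β-acyl substituents protect against ionisation.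

Step 11
Reactants: 22 trimethyl ether
Product: 23 (2S,3R)-2-(4-bromophenyl)-3-[(2S,3R)-2-(4-bromophenyl)-7-hydroxy-4-oxochroman-3-yl]-5,7-dihydroxychroman-4-one
Conditions: BBr3 (10 equiv), CH2Cl2, −78 → 23 °C; then H2O
Reagents that add atoms: none
Why: BBr3 cleavage of the three aryl methyl ethers is placed here, while both B rings are still electron-poor bromophenyl groups, so that the Lewis acid should not ionise C2–O1 or C2''–O1'' and epimerise C2 or C2''.

Step 12
Reactants: 23 dibromide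
Product: 24 (2S,3R)-5,7-dihydroxy-3-{(2S,3R)-7-hydroxy-4-oxo-2-[4-(4,4,5,5-tetramethyl-1,3,2-dioxaborolan-2-yl)phenyl]chroman-3-yl}-2-[4-(4,4,5,5-tetramethyl-1,3,2-dioxaborolan-2-yl)phenyl]chroman-4-one
Conditions: B2pin2 (3 equiv), KOAc (8 equiv), Pd(dppf)Cl2 (10 mol%), 1,4-dioxane, 85 °C
Reagents that add atoms: bis(pinacolato)diboron, CC1(C)OB(OC1(C)C)B1OC(C)(C)C(C)(C)O1
Why: Miyaura borylation of both aryl bromides should tolerate the free phenols, and KOAc is too weak a base to open the chromanone rings by enolisation and β-elimination.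

Step 13
Reactants: 24 bis(boronate)
Product: 25 (2S,3R)-5,7-dihydroxy-3-[(2S,3R)-7-hydroxy-2-(4-hydroxyphenyl)-4-oxochroman-3-yl]-2-(4-hydroxyphenyl)chroman-4-one (target, CNP0138443.1)
Conditions: H2O2 (30% aq., 10 equiv), THF/pH 7.4 phosphate buffer, 0 → 23 °C
Reagents that add atoms: hydrogen peroxide, OO
Why: oxidative ipso-hydroxylation of the aryl boronates (1,2-shift of aryl from boron to oxygen, then hydrolysis) runs near neutral pH, so the 4-hydroxyphenyl flavanone should form without base-induced ring opening.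

**Compound list**

1 | succinyl chloride | O=C(Cl)CCC(=O)Cl | starting material
2 | (R)-4-benzyl-1,3-oxazolidin-2-one | O=C1N[C@H](Cc2ccccc2)CO1 | starting material
3 | 1,4-bis[(4R)-4-benzyl-2-oxo-1,3-oxazolidin-3-yl]butane-1,4-dione | O=C(CCC(=O)N1C(=O)OC[C@H]1Cc1ccccc1)N1C(=O)OC[C@H]1Cc1ccccc1 | intermediate
4 | 4-bromobenzaldehyde | O=Cc1ccc(Br)cc1 | starting material
5 | (2R,3R)-1,4-bis[(4R)-4-benzyl-2-oxo-1,3-oxazolidin-3-yl]-2,3-bis[(R)-(4-bromophenyl)(hydroxy)methyl]butane-1,4-dione | O[C@@H](c1ccc(Br)cc1)[C@H](C(=O)N1C(=O)OC[C@H]1Cc1ccccc1)[C@@H](C(=O)N1C(=O)OC[C@H]1Cc1ccccc1)[C@@H](O)c1ccc(Br)cc1 | intermediate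
6 | (3R,3aR,6R,6aR)-3,6-bis(4-bromophenyl)tetrahydro-1H,3H-furo[3,4-c]furan-1,4-dione | O=C1O[C@@H](c2ccc(Br)cc2)[C@H]2[C@@H]1[C@H](c1ccc(Br)cc1)OC2=O | intermediate
7 | (1R,2S,3S,4R)-1,4-bis(4-bromophenyl)-2,3-bis(hydroxymethyl)butane-1,4-diol | O[C@@H](c1ccc(Br)cc1)[C@H](CO)[C@@H](CO)[C@@H](O)c1ccc(Br)cc1 | intermediate
8 | (1R,2S,3S,4R)-1,4-bis(4-bromophenyl)-2,3-bis{[tert-butyl(diphenyl)silyl]oxymethyl}butane-1,4-diol | O[C@@H](c1ccc(Br)cc1)[C@H](CO[Si](c1ccccc1)(c1ccccc1)C(C)(C)C)[C@@H](CO[Si](c1ccccc1)(c1ccccc1)C(C)(C)C)[C@@H](O)c1ccc(Br)cc1 | intermediate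
9 | (4R,5S,6S,7R)-4,7-bis(4-bromophenyl)-5,6-bis{[tert-butyl(diphenyl)silyl]oxymethyl}-1,3,2-dioxathiepane 2-oxide | O=S1O[C@@H](c2ccc(Br)cc2)[C@H](CO[Si](c2ccccc2)(c2ccccc2)C(C)(C)C)[C@@H](CO[Si](c2ccccc2)(c2ccccc2)C(C)(C)C)[C@H](c2ccc(Br)cc2)O1 | intermediate
10 | (4R,5S,6S,7R)-4,7-bis(4-bromophenyl)-5,6-bis{[tert-butyl(diphenyl)silyl]oxymethyl}-1,3,2-dioxathiepane 2,2-dioxide | O=S1(=O)O[C@@H](c2ccc(Br)cc2)[C@H](CO[Si](c2ccccc2)(c2ccccc2)C(C)(C)C)[C@@H](CO[Si](c2ccccc2)(c2ccccc2)C(C)(C)C)[C@H](c2ccc(Br)cc2)O1 | intermediate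
11 | 3-methoxyphenol | COc1cccc(O)c1 | starting material
12 | cesium (1R,2S,3S,4S)-1,4-bis(4-bromophenyl)-2,3-bis{[tert-butyl(diphenyl)silyl]oxymethyl}-4-(3-methoxyphenoxy)butyl sulfate | COc1cccc(c1)O[C@H](c1ccc(Br)cc1)[C@H](CO[Si](c1ccccc1)(c1ccccc1)C(C)(C)C)[C@@H](CO[Si](c1ccccc1)(c1ccccc1)C(C)(C)C)[C@@H](OS(=O)(=O)[O-])c1ccc(Br)cc1.[Cs+] | intermediate
13 | (1R,2S,3S,4S)-1,4-bis(4-bromophenyl)-2,3-bis{[tert-butyl(diphenyl)silyl]oxymethyl}-4-(3-methoxyphenoxy)butan-1-ol | COc1cccc(c1)O[C@H](c1ccc(Br)cc1)[C@H](CO[Si](c1ccccc1)(c1ccccc1)C(C)(C)C)[C@@H](CO[Si](c1ccccc1)(c1ccccc1)C(C)(C)C)[C@@H](O)c1ccc(Br)cc1 | intermediate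
14 | 3,5-dimethoxyphenol | COc1cc(O)cc(OC)c1 | starting material
15 | (1S,2S,3S,4S)-1,4-bis(4-bromophenyl)-1-(3,5-dimethoxyphenoxy)-4-(3-methoxyphenoxy)-2,3-bis{[tert-butyl(diphenyl)silyl]oxymethyl}butane | COc1cccc(c1)O[C@H](c1ccc(Br)cc1)[C@H](CO[Si](c1ccccc1)(c1ccccc1)C(C)(C)C)[C@@H](CO[Si](c1ccccc1)(c1ccccc1)C(C)(C)C)[C@H](Oc1cc(OC)cc(OC)c1)c1ccc(Br)cc1 | intermediate
16 | (2S,3S)-2-[(S)-(4-bromophenyl)(3-methoxyphenoxy)methyl]-3-[(S)-(4-bromophenyl)(3,5-dimethoxyphenoxy)methyl]butane-1,4-diol | COc1cccc(c1)O[C@H](c1ccc(Br)cc1)[C@H](CO)[C@@H](CO)[C@H](Oc1cc(OC)cc(OC)c1)c1ccc(Br)cc1 | intermediate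
17 | (2R,3R)-2-[(S)-(4-bromophenyl)(3-methoxyphenoxy)methyl]-3-[(S)-(4-bromophenyl)(3,5-dimethoxyphenoxy)methyl]butanedial | COc1cccc(c1)O[C@H](c1ccc(Br)cc1)[C@H](C=O)[C@@H](C=O)[C@H](Oc1cc(OC)cc(OC)c1)c1ccc(Br)cc1 | intermediate
18 | (2R,3R)-2-[(S)-(4-bromophenyl)(3-methoxyphenoxy)methyl]-3-[(S)-(4-bromophenyl)(3,5-dimethoxyphenoxy)methyl]butanedioic acid | COc1cccc(c1)O[C@H](c1ccc(Br)cc1)[C@H](C(=O)O)[C@@H](C(=O)O)[C@H](Oc1cc(OC)cc(OC)c1)c1ccc(Br)cc1 | intermediate
19 | (3R,4R)-3-[(S)-(4-bromophenyl)(3-methoxyphenoxy)methyl]-4-[(S)-(4-bromophenyl)(3,5-dimethoxyphenoxy)methyl]oxolane-2,5-dione | COc1cccc(c1)O[C@H](c1ccc(Br)cc1)[C@@H]1C(=O)OC(=O)[C@H]1[C@H](Oc1cc(OC)cc(OC)c1)c1ccc(Br)cc1 | intermediate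
20 | (2R,3S)-3-(4-bromophenyl)-2-[(2S,3R)-2-(4-bromophenyl)-5,7-dimethoxy-4-oxochroman-3-yl]-3-(3-methoxyphenoxy)propanoic acid | COc1cccc(c1)O[C@H](c1ccc(Br)cc1)[C@H](C(=O)O)[C@H]1C(=O)c2c(OC)cc(OC)cc2O[C@@H]1c1ccc(Br)cc1 | intermediate
21 | mixed anhydride of acid 20 with trifluoroacetic acid | COc1cccc(c1)O[C@H](c1ccc(Br)cc1)[C@H](C(=O)OC(=O)C(F)(F)F)[C@H]1C(=O)c2c(OC)cc(OC)cc2O[C@@H]1c1ccc(Br)cc1 | intermediate
22 | (2S,3R)-2-(4-bromophenyl)-3-[(2S,3R)-2-(4-bromophenyl)-7-methoxy-4-oxochroman-3-yl]-5,7-dimethoxychroman-4-one | O=C1c2ccc(OC)cc2O[C@H](c2ccc(Br)cc2)[C@H]1[C@H]1C(=O)c2c(OC)cc(OC)cc2O[C@@H]1c1ccc(Br)cc1 | intermediate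
23 | (2S,3R)-2-(4-bromophenyl)-3-[(2S,3R)-2-(4-bromophenyl)-7-hydroxy-4-oxochroman-3-yl]-5,7-dihydroxychroman-4-one | O=C1c2ccc(O)cc2O[C@H](c2ccc(Br)cc2)[C@H]1[C@H]1C(=O)c2c(O)cc(O)cc2O[C@@H]1c1ccc(Br)cc1 | intermediate
24 | (2S,3R)-5,7-dihydroxy-3-{(2S,3R)-7-hydroxy-4-oxo-2-[4-(4,4,5,5-tetramethyl-1,3,2-dioxaborolan-2-yl)phenyl]chroman-3-yl}-2-[4-(4,4,5,5-tetramethyl-1,3,2-dioxaborolan-2-yl)phenyl]chroman-4-one | O=C1c2ccc(O)cc2O[C@H](c2ccc(B3OC(C)(C)C(C)(C)O3)cc2)[C@H]1[C@H]1C(=O)c2c(O)cc(O)cc2O[C@@H]1c1ccc(B2OC(C)(C)C(C)(C)O2)cc1 | intermediate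
25 | (2S,3R)-5,7-dihydroxy-3-[(2S,3R)-7-hydroxy-2-(4-hydroxyphenyl)-4-oxochroman-3-yl]-2-(4-hydroxyphenyl)chroman-4-one | O=C1c2ccc(O)cc2O[C@H](c2ccc(O)cc2)[C@H]1[C@H]1C(=O)c2c(O)cc(O)cc2O[C@@H]1c1ccc(O)cc1 | target

**Step count and risks**

Total step count: 13. Longest linear sequence: 13 steps (1 and 2 to 25).

Steps most likely to fail:

Step 10 (key step). What may go wrong: loss of an aryloxy group by acid-promoted β-elimination or benzylic ionisation before the ring closes, or arrest after the first acylation. Fallback: the two acylations are run one at a time under Lewis-acid control. Setting out from 18, dicyclohexylcarbodiimide in CH2Cl2 at 0 °C gives the cyclic anhydride 19, now isolated. SnCl4 in CH2Cl2 at −40 °C should open it on the more nucleophilic 3,5-dimethoxyphenoxy ring to give the keto acid 20, which is isolated. Oxalyl chloride with catalytic DMF then converts its single carboxyl group (no anhydride can form now) into (2R,3S)-3-(4-bromophenyl)-2-[(2S,3R)-2-(4-bromophenyl)-5,7-dimethoxy-4-oxochroman-3-yl]-3-(3-methoxyphenoxy)propanoyl chloride F1. After the excess reagent is evaporated, SnCl4 in CH2Cl2 at −78 → −20 °C closes ring C and the route is rejoined at 22.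

Step 2. What may go wrong: incomplete second enolisation or second addition, which would stop at a mono-adduct lactone, or erosion of facial control in the second aldol addition. Fallback: the dilactone is made as the racemate and resolved. Setting out from 4, the dilithium dienolate of commercial di-tert-butyl succinate (LDA, THF, −78 °C) is added to two equivalents of 4 to give di-tert-butyl 2,3-bis[(4-bromophenyl)(hydroxy)methyl]butanedioate F2 as a mixture of diastereomers. CF3CO2H in CH2Cl2 removes both tert-butyl groups and lactonises, and the crystalline exo,exo-dilactone is collected as racemic 3,6-bis(4-bromophenyl)tetrahydro-1H,3H-furo[3,4-c]furan-1,4-dione F3. Preparative chromatography on a chiral stationary phase separates the enantiomers, and the (3R,3aR,6R,6aR) enantiomer is 6, where the route is rejoined.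

Step 7. What may go wrong: elimination of the alkoxyphosphonium ion to the styrene, or failure of the crowded carbinol to be activated at all. Fallback: the leaving group is installed separately and displaced by a free phenoxide. Setting out from 13, MsCl and Et3N in CH2Cl2 at −20 °C give (1R,2S,3S,4S)-1,4-bis(4-bromophenyl)-2,3-bis{[tert-butyl(diphenyl)silyl]oxymethyl}-4-(3-methoxyphenoxy)butyl methanesulfonate F4. Cesium 3,5-dimethoxyphenoxide (from 14 and Cs2CO3) in DMF at 40–60 °C should displace it with inversion, and the route is rejoined at 15.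

**Further compounds**

F1 | step 10 | (2R,3S)-3-(4-bromophenyl)-2-[(2S,3R)-2-(4-bromophenyl)-5,7-dimethoxy-4-oxochroman-3-yl]-3-(3-methoxyphenoxy)propanoyl chloride | COc1cccc(c1)O[C@H](c1ccc(Br)cc1)[C@H](C(=O)Cl)[C@H]1C(=O)c2c(OC)cc(OC)cc2O[C@@H]1c1ccc(Br)cc1
F2 | step 2 | di-tert-butyl 2,3-bis[(4-bromophenyl)(hydroxy)methyl]butanedioate (mixture of diastereomers, configuration not defined) | CC(C)(C)OC(=O)C(C(O)c1ccc(Br)cc1)C(C(O)c1ccc(Br)cc1)C(=O)OC(C)(C)C
F3 | step 2 | racemic exo,exo-3,6-bis(4-bromophenyl)tetrahydro-1H,3H-furo[3,4-c]furan-1,4-dione (both enantiomers, 1:1) | O=C1O[C@@H](c2ccc(Br)cc2)[C@H]2[C@@H]1[C@H](c1ccc(Br)cc1)OC2=O.O=C1O[C@H](c2ccc(Br)cc2)[C@@H]2[C@H]1[C@@H](c1ccc(Br)cc1)OC2=O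
F4 | step 7 | (1R,2S,3S,4S)-1,4-bis(4-bromophenyl)-2,3-bis{[tert-butyl(diphenyl)silyl]oxymethyl}-4-(3-methoxyphenoxy)butyl methanesulfonate | COc1cccc(c1)O[C@H](c1ccc(Br)cc1)[C@H](CO[Si](c1ccccc1)(c1ccccc1)C(C)(C)C)[C@@H](CO[Si](c1ccccc1)(c1ccccc1)C(C)(C)C)[C@@H](OS(C)(=O)=O)c1ccc(Br)cc1
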